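**Retrosynthetic overview**

1. The target is reached last by O-dealkylation of its 7-ethyl ether with BBr3.
2. The strategy rests on ring A: oxygen at C5 and C7 in a 1,3 relation, the C5 hydroxyl peri to the C4 carbonyl, bare CH at C6 and C8, and fusion to the pyranone ring through C4a–C8a. A ketene (carbonyl carbon = C5, CH = C8) and an ynol ether (C6–C7) deliver exactly this pattern when annulated onto the C2=C3 bond of a preformed 4-pyranone.
3. Key disconnection: C4a–C5, C5–C6 and C7–C8 (C8–C8a arises in the Wolff shift), leading back to 2-(2-diazoacetyl)-6-nonacosyl-4H-pyran-4-one and ethoxyacetylene.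
4. The diazo ketone comes from 6-nonacosyl-4-oxo-4H-pyran-2-carboxylic acid (SOCl2, then CH2N2). The acid comes from acid cyclodehydration of a 2,4,6-triketo ester, made from tritriacontane-2,4-dione and diethyl oxalate, the diketone from acetylacetone and 1-bromooctacosane.
5. Ring order: pyranone ring first (step 3), ring A last (step 6). The target has no stereocentre.

Key step: step 6

Remark: 1-bromooctacosane is taken as purchasable (otherwise one step from commercial octacosan-1-ol). All intermediates with the C29 chain are waxy solids, so reactions are run in THF, toluene or chlorinated solvents, warmed where solubility requires.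

**Route**

Step 1
Reactants: 1 pentane-2,4-dione (acetylacetone); 2 1-bromooctacosane
Product: 3 tritriacontane-2,4-dione
Conditions: 1 (1.3 equiv), LiN(iPr)2 (2.6 equiv), THF, 0 °C; then 2 in warm THF, 0 → 40 °C; aq. HCl
Reagents that add atoms: none
Why: The 1,3-dianion of the β-diketone should react only at its more basic terminal carbon with the primary bromide (SN2 dianion alkylation), the methyl carbon of 1 becoming the twenty-ninth chain carbon.

Step 2
Reactants: 3 tritriacontane-2,4-dione; 4 diethyl oxalate
Product: 5 ethyl 2,4,6-trioxopentatriacontanoate (enol tautomers)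
Conditions: NaH (4 equiv), 4 (2 equiv), 1,2-dimethoxyethane, 85 °C; then cold aq. HCl
Reagents that add atoms: none
Why: Claisen condensation of the β-diketone at its terminal carbon under excess NaH should favour the methyl group over the chain methylene, the product being withdrawn as its polyenolate so that the keto ester is not attacked again.

Step 3
Reactants: 5 ethyl 2,4,6-trioxopentatriacontanoate
Product: 7 6-nonacosyl-4-oxo-4H-pyran-2-carboxylic acid, via pyranone ethyl ester 6 (not isolated)
Conditions: conc. HCl, AcOH, 100 °C
Reagents that add atoms: water, O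
Why: Acid-catalysed cyclodehydration of the 1,3,5-tricarbonyl array (C6 enol oxygen onto the C2 ketone, then loss of water) should give the 4-pyranone, and the same hot aqueous acid hydrolyses the ester without the ring opening that hydroxide could cause.

Step 4
Reactants: 7 6-nonacosyl-4-oxo-4H-pyran-2-carboxylic acid
Product: 8 6-nonacosyl-4-oxo-4H-pyran-2-carbonyl chloride
Conditions: SOCl2 (5 equiv), toluene, 75 °C; volatiles removed with toluene; used crude
Reagents that add atoms: thionyl chloride, O=S(Cl)Cl
Why: Acid chloride formation with SOCl2 is standard for 4-pyranone-2-carboxylic acids; no formamide catalyst is added, so the pyranone carbonyl is not converted into a chloropyrylium salt.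

Step 5
Reactants: 8 6-nonacosyl-4-oxo-4H-pyran-2-carbonyl chloride
Product: 9 2-(2-diazoacetyl)-6-nonacosyl-4H-pyran-4-one
Conditions: CH2N2 (3.5 equiv), Et2O/THF, 0 °C; excess quenched with AcOH; work-up in dim light
Reagents that add atoms: diazomethane, C=[N+]=[N-]
Why: Acylation of diazomethane by the acid chloride (first stage of an Arndt–Eistert sequence) should be much faster at 0 °C than dipolar cycloaddition to the pyranone double bond, and the excess reagent takes up HCl so that no chloromethyl ketone forms.

Step 6
Reactants: 9 2-(2-diazoacetyl)-6-nonacosyl-4H-pyran-4-one; 10 ethoxyacetylene (ethoxyethyne)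
Product: 15 7-ethoxy-5-hydroxy-2-nonacosyl-4H-chromen-4-one, via pyranyl ketene 11 (not isolated), via ethoxycyclobutenone 12 (not isolated), via dienylketene 13 (not isolated), via 4aH-chromenedione 14 (not isolated)
Conditions: 10 (3 equiv), ClCH2CH2Cl (0.02 M), violet LED (ca. 400 nm), 20 °C; excess 10 evaporated; then toluene, 100 °C, dark
Reagents that add atoms: none
Why: Proposed new method: Violet light should excite only the diazo ketone (the pyranone core and the 5-hydroxychromone product do not absorb there), so N2 is lost and the pyranyl group shifts from the carbonyl carbon to the diazo carbon (Wolff rearrangement, forming C8–C8a) to give ketene 11, whose carbonyl carbon becomes C5 and whose CH becomes C8; [2+2] cycloaddition with ethoxyacetylene then gives cyclobutenone 12 and forms C5–C6 and C7–C8. Heating opens 12 by a reversible conrotatory four-electron process, and only dienylketene 13, in which the pyranyl group has turned inward (cis to the ketene arm), is drained by disrotatory six-electron electrocyclisation of the ketene carbon onto pyranone C3 (the future C4a); this closes ring A, and enolisation of the doubly activated C4a–H of 14 gives the phenol. The closest known reaction type is the photochemical Wolff variant of the Danheiser benzannulation of alkenyl, aryl and heteroaryl α-diazo ketones with alkoxy- and siloxyalkynes, which has not been run with a 4-pyranone as the terminating π bond; it should work here because the C2=C3 bond is held s-cis in its ring, is an enol ether whose β carbon (C3) is nucleophilic toward the ketene carbon, and has little aromatic stabilisation to lose. No stereocentre survives, since the sp3 carbons of 12 and 14 both become planar again. The step needs regioselectivity in the [2+2] addition, secured by the polarisation of the ynol ether (electrophilic ketene carbon to the nucleophilic CH terminus, placing OEt at C7), and closure onto C3 in preference to capture of the ketenes by the product phenol, which the hydrogen bond from the C5 hydroxyl to the C4 carbonyl and high dilution should secure.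

Step 7
Reactants: 15 7-ethoxy-5-hydroxy-2-nonacosyl-4H-chromen-4-one
Product: 16 5,7-dihydroxy-2-nonacosyl-4H-chromen-4-one (target)
Conditions: BBr3 (5 equiv), CH2Cl2, −78 °C → rt; then ice water
Reagents that add atoms: none
Why: Lewis-acid ether cleavage (boron binds the ether oxygen and bromide removes the ethyl group by SN2) should free the C7 hydroxyl; the excess covers the reagent bound by the C4 carbonyl/C5 hydroxyl chelate, and the chromone core and saturated chain are inert.

**Compound list**

1 | pentane-2,4-dione (acetylacetone) | CC(=O)CC(C)=O | starting material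
2 | 1-bromooctacosane | CCCCCCCCCCCCCCCCCCCCCCCCCCCCBr | starting material
3 | tritriacontane-2,4-dione | CCCCCCCCCCCCCCCCCCCCCCCCCCCCCC(=O)CC(C)=O | intermediate
4 | diethyl oxalate | CCOC(=O)C(=O)OCC | starting material
5 | ethyl 2,4,6-trioxopentatriacontanoate | CCCCCCCCCCCCCCCCCCCCCCCCCCCCCC(=O)CC(=O)CC(=O)C(=O)OCC | intermediate
6 | ethyl 6-nonacosyl-4-oxo-4H-pyran-2-carboxylate | CCCCCCCCCCCCCCCCCCCCCCCCCCCCCc1cc(=O)cc(C(=O)OCC)o1 | intermediate (not isolated)
7 | 6-nonacosyl-4-oxo-4H-pyran-2-carboxylic acid | CCCCCCCCCCCCCCCCCCCCCCCCCCCCCc1cc(=O)cc(C(=O)O)o1 | intermediate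
8 | 6-nonacosyl-4-oxo-4H-pyran-2-carbonyl chloride | CCCCCCCCCCCCCCCCCCCCCCCCCCCCCc1cc(=O)cc(C(=O)Cl)o1 | intermediate
9 | 2-(2-diazoacetyl)-6-nonacosyl-4H-pyran-4-one | CCCCCCCCCCCCCCCCCCCCCCCCCCCCCc1cc(=O)cc(C(=O)C=[N+]=[N-])o1 | intermediate
10 | ethoxyacetylene (ethoxyethyne) | C#COCC | starting material
11 | 2-(6-nonacosyl-4-oxo-4H-pyran-2-yl)ethen-1-one (pyranyl ketene) | CCCCCCCCCCCCCCCCCCCCCCCCCCCCCc1cc(=O)cc(C=C=O)o1 | intermediate (not isolated)
12 | 3-ethoxy-4-(6-nonacosyl-4-oxo-4H-pyran-2-yl)cyclobut-2-en-1-one (racemic) | CCCCCCCCCCCCCCCCCCCCCCCCCCCCCc1cc(=O)cc(C2C(=O)C=C2OCC)o1 | intermediate (not isolated)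
13 | (3E)-3-ethoxy-4-(6-nonacosyl-4-oxo-4H-pyran-2-yl)buta-1,3-dien-1-one (ketene arm cis to the pyranyl group) | CCCCCCCCCCCCCCCCCCCCCCCCCCCCCc1cc(=O)cc(/C=C(\C=C=O)OCC)o1 | intermediate (not isolated)
14 | 7-ethoxy-2-nonacosyl-4aH-chromene-4,5-dione (racemic) | CCCCCCCCCCCCCCCCCCCCCCCCCCCCCC1=CC(=O)C2C(=O)C=C(OCC)C=C2O1 | intermediate (not isolated)
15 | 7-ethoxy-5-hydroxy-2-nonacosyl-4H-chromen-4-one | CCCCCCCCCCCCCCCCCCCCCCCCCCCCCc1cc(=O)c2c(O)cc(OCC)cc2o1 | intermediate
16 | 5,7-dihydroxy-2-nonacosyl-4H-chromen-4-one | CCCCCCCCCCCCCCCCCCCCCCCCCCCCCc1cc(=O)c2c(O)cc(O)cc2o1 | target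

**Step count and risks**

Total step count: 7. Longest linear sequence: 7 steps (from 1 or 2 to 16).

Steps most likely to fail:

1. Step 6 (Proposed new method). The six-electron closure of the dienylketene onto pyranone C3 may not compete with ketene oligomerisation, or the sequence may stall at the cyclobutenone; light-induced decay of the pyranone is a further risk. Fallback with known chemistry, in which ring A is taken from an aromatic starting material instead of being built: it sets out from bromide 2 and returns to the route at target 16. Commercial 1-(2-hydroxy-4,6-dimethoxyphenyl)ethanone undergoes Claisen condensation with ethyl acetate (NaH, THF) to give 1-(2-hydroxy-4,6-dimethoxyphenyl)butane-1,3-dione F1. Acid cyclodehydration (HCl, AcOH) should give 5,7-dimethoxy-2-methyl-4H-chromen-4-one F2. Its lateral lithium dienolate (LiN(iPr)2, THF/DMPU, −78 °C) is alkylated at the methyl carbon by 2 to give 5,7-dimethoxy-2-nonacosyl-4H-chromen-4-one F3. BBr3 in CH2Cl2 then removes both methyl groups to reach 16.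

2. Step 5. Diazomethane may add as a 1,3-dipole across the acyl-activated C2=C3 bond of the pyranone, or HCl may convert the diazo ketone into the chloromethyl ketone. The fallback avoids diazomethane; it sets out from acid chloride 8 and returns at diazo ketone 9. Compound 8 acylates Meldrum's acid (pyridine, CH2Cl2, 0 °C) to give 5-[hydroxy(6-nonacosyl-4-oxo-4H-pyran-2-yl)methylidene]-2,2-dimethyl-1,3-dioxane-4,6-dione F4. Heating in aqueous AcOH should give the methyl ketone 2-acetyl-6-nonacosyl-4H-pyran-4-one F5. Kinetic enolisation of the acetyl group (LiN(SiMe3)2, THF, −78 °C) and trapping with CF3CO2CH2CF3 gives 4,4,4-trifluoro-1-(6-nonacosyl-4-oxo-4H-pyran-2-yl)butane-1,3-dione F6. Detrifluoroacetylative diazo transfer (MsN3, Et3N, H2O, MeCN) then gives 9.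

3. Step 2. Acylation may occur at the chain methylene, ethoxide may cleave the diketone by retro-Claisen reaction, or waxy sodium enolates may precipitate and stop the conversion. The fallback inverts the order of bond formation so that no regiochemical choice arises; it sets out from 1 and 4 and returns at acid 7. Claisen condensation of 1 with 4 (NaOEt, EtOH) gives ethyl 2,4,6-trioxoheptanoate F7. Hot conc. HCl cyclises and hydrolyses it to 6-methyl-4-oxo-4H-pyran-2-carboxylic acid F8. Its dianion (LiN(iPr)2, 2.2 equiv, THF/DMPU, −78 → 0 °C; carboxylate plus lateral dienolate) is alkylated at the 6-methyl carbon by bromide 2 to give 7 directly.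

**Further compounds**

F1 | step 6 | 1-(2-hydroxy-4,6-dimethoxyphenyl)butane-1,3-dione | CC(=O)CC(=O)c1c(O)cc(OC)cc1OC
F2 | step 6 | 5,7-dimethoxy-2-methyl-4H-chromen-4-one | Cc1cc(=O)c2c(OC)cc(OC)cc2o1
F3 | step 6 | 5,7-dimethoxy-2-nonacosyl-4H-chromen-4-one | CCCCCCCCCCCCCCCCCCCCCCCCCCCCCc1cc(=O)c2c(OC)cc(OC)cc2o1
F4 | step 5 | 5-[hydroxy(6-nonacosyl-4-oxo-4H-pyran-2-yl)methylidene]-2,2-dimethyl-1,3-dioxane-4,6-dione | CCCCCCCCCCCCCCCCCCCCCCCCCCCCCc1cc(=O)cc(C(O)=C2C(=O)OC(C)(C)OC2=O)o1
F5 | step 5 | 2-acetyl-6-nonacosyl-4H-pyran-4-one | CCCCCCCCCCCCCCCCCCCCCCCCCCCCCc1cc(=O)cc(C(C)=O)o1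
F6 | step 5 | 4,4,4-trifluoro-1-(6-nonacosyl-4-oxo-4H-pyran-2-yl)butane-1,3-dione | CCCCCCCCCCCCCCCCCCCCCCCCCCCCCc1cc(=O)cc(C(=O)CC(=O)C(F)(F)F)o1
F7 | step 2 | ethyl 2,4,6-trioxoheptanoate | CC(=O)CC(=O)CC(=O)C(=O)OCC
F8 | step 2 | 6-methyl-4-oxo-4H-pyran-2-carboxylic acid | Cc1cc(=O)cc(C(=O)O)o1
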